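(The data were computed with constants of no real substance.)

The leftover substrate of the north run is where I start: 88.9% of the charge went in as substrate, and 73.6% stands at 3.00 min.

| flask | substrate | other conformer | temperature | remark | time |
|---|---|---|---|---|---|
| north | 2 M | 0.25 M | 80 °C | run made earlier |  |
| noon | 1.0 M | 0.250 M | 80 °C |  | 15 min |
| midnight | 1.0 M | 0.250 M | 55 °C |  | 15 min |
| dawn | 1.0 M | 0.250 M | 30 °C |  | 15 min |

- north (time / min: target / %, substrate / %): 0.250: 1.2, 89.4; 0.833: 1.8, 83.9; 1.33: 5.9, 84.6; 2.00: 8.6, 80.7; 3.00: 12.3, 73.6

(each reading ± 1 percentage point)

- in a conversion other conformer counts as not yet reacted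
- the earlier runs do not show what temperature does; that part of a forecast is a guess

* the flask that comes out highest in amount of target, in percent of the substrate and other conformer together charged, or "all alike" when all lie within 1.5 percentage points (noon / midnight / dawn / all alike)
* target at the end, in percent of the substrate and other conformer together charged, noon
* target at the end, in percent of the substrate and other conformer together charged, midnight
* target at the end, in percent of the substrate and other conformer together charged, dawn

I treat that loss as first order in [substrate], which a single charge cannot prove. The last reading then gives a loss constant of 0.0629 min⁻¹. I call the time in which such a loss halves the substrate the substrate life, 11.0 min at 80 °C. It is a reading and carries the scatter.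

Now the ladder, fastest rung first. The north run ends at 3.00 min, which is shorter than the life, so it shows the start of a flask. On this rung I follow one molecule leaving substrate and ask its chance of arriving as target. Target gained over substrate lost reads 80.5%, my selectivity at the fork, and this too carries the scatter.

The next rung is the life itself. The asked 15 min stands above it and holds 1.36 lives. So in noon, at the same temperature, I expect 38.9% of the charged substrate to remain. If target stays where it arrives, noon holds 39.3% of target. For midnight and dawn I have no rung, since temperature is untouched by the north run.

The forecast names noon as highest, with 43%, 7% and 0.7% of target in noon, midnight and dawn, its noon figure “allowing for slowing or reversibility” and higher than mine.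

The flasks give 21.1% in noon, 4.57% in midnight and 0.217% in dawn, so noon stands highest.

    target ⇌ isomer of the product B (K = 17.0, k = 0.120 min⁻¹, Ea = 103 kJ mol⁻¹, ΔH = −14.0 kJ mol⁻¹)
    target ⇌ isomer of the product A (K = 0.140, k = 0.00150 min⁻¹, Ea = 120 kJ mol⁻¹, ΔH = −61.0 kJ mol⁻¹)
    2 substrate → self-condensation product (k = 2.00 × 10⁻⁵ M⁻¹ min⁻¹, Ea = 105 kJ mol⁻¹)
    substrate ⇌ other conformer (K = 0.0850, k = 0.0350 min⁻¹, Ea = 95.0 kJ mol⁻¹, ΔH = −7.00 kJ mol⁻¹)
    substrate → target (k = 0.0590 min⁻¹, Ea = 103 kJ mol⁻¹)
    other conformer → isomer of the product A (k = 0.250 min⁻¹, Ea = 108 kJ mol⁻¹)
    (constants at 80 °C)

Noon has not come to rest. It keeps 40% of its charged substrate against my 38.9%, yet my figure of 39.3% for target stands above the 21.1% it holds, with 29.0% of isomer of the product B beside it. The north charge left to the same 15 min, the same 1.36 lives, gives 21.6% of target. Ten times the time is 13.6 lives in noon: substrate reaches 0%, isomer of the product B 87.8%, and target falls to 5.69%. Midnight over that time climbs to 20.7% of target with 43.3% of substrate still there, and dawn reaches 2.11%.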